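**Remark on the structure:** the SMILES is read as (S) at the side-chain carbinol, (R) at the side-chain oxirane CH and (S) at all four ring stereocentres, with both esters (Z) (angelates). The ring oxirane is therefore cis to the side chain and trans to the ring acyloxy group.

## Retrosynthetic overview

1. Target 28 ← twofold angeloylation of diol 24 ← enolate hydroxylation of cis-epoxy ketone 21 ← Luche reduction, hydroxyl-directed epoxidation and reoxidation of carvone-type enone 18, whose side-chain oxirane comes from a Shi epoxidation of 17.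
2. Key disconnection: cyclohexenone 17 ← [3+3] annulation of 3-oxopentanoic acid 13 (a butan-2-one bis-nucleophile, CO2H as traceless activator) with dienal 10. Conjugate addition makes the bond between the acyloxy-bearing ring CH and the ring CH that carries the side chain; aldol condensation makes the bond between the two ring oxirane carbons, first as the enone C=C.
3. Enabling feature: in the six-membered carbocycle the ketone carbon lies between two α-carbons (the O-substituted CH and the methyl-bearing oxirane carbon), and the oxirane CH is β to the ketone across the quaternary carbon and 1,5 to it across CH(side chain)–CH2. The ring is thus a 1,5-keto aldehyde with the ring oxirane as a masked enone.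
4. Dienal 10 ← ethyl (R)-4-chloro-3-hydroxybutanoate 1 (source of the side-chain carbinol), alkenyl Grignard reagent 2, Eschenmoser methylenation, Wittig homologation.
5. Ring order: cyclohexenone (step 7), side-chain oxirane (step 8), ring-fused oxirane (step 10).

Key step: step 7

## Route

Step 1
Reactants: 1 ethyl (R)-4-chloro-3-hydroxybutanoate; 2 (2-methylprop-1-en-1-yl)magnesium bromide
Product: 4 ethyl (S)-3-hydroxy-6-methylhept-5-enoate, via oxirane ester 3 (not isolated)
Conditions: 2 (3 equiv), CuI (10 mol%), THF, −40 → 0 °C; aq. NH4Cl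
Reagents that add atoms: none
Why: The first equivalent of 2 deprotonates the hydroxyl, the alkoxide closes to oxirane 3 with loss of chloride, and copper-catalysed SN2 opening of the oxirane at its terminal CH2 by the alkenyl Grignard reagent (cuprate epoxide opening) leaves the carbinol stereocentre untouched, so only its descriptor changes from R to S.

Step 2
Reactants: 4 ethyl (S)-3-hydroxy-6-methylhept-5-enoate
Product: 5 ethyl (S)-3-[(tert-butyldimethylsilyl)oxy]-6-methylhept-5-enoate
Conditions: TBSCl, imidazole, DMF, rt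
Reagents that add atoms: tert-butyldimethylsilyl chloride, CC(C)(C)[Si](C)(C)Cl
Why: Standard silyl ether formation masks the secondary hydroxyl for the hydride and base steps ahead.

Step 3
Reactants: 5 ethyl (S)-3-[(tert-butyldimethylsilyl)oxy]-6-methylhept-5-enoate
Product: 6 (S)-3-[(tert-butyldimethylsilyl)oxy]-6-methylhept-5-enal
Conditions: i-Bu2AlH (1.1 equiv), CH2Cl2, −78 °C; aq. KNaC4H4O6
Reagents that add atoms: none
Why: Partial ester reduction with i-Bu2AlH at −78 °C should stop at the aldehyde because the tetrahedral aluminium hemiacetal survives until work-up.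

Step 4
Reactants: 6 (S)-3-[(tert-butyldimethylsilyl)oxy]-6-methylhept-5-enal
Product: 8 (S)-3-[(tert-butyldimethylsilyl)oxy]-6-methyl-2-methylidenehept-5-enal, via Mannich base 7 (not isolated)
Conditions: CH2=NMe2 I, Et3N, CH2Cl2, rt
Reagents that add atoms: N,N-dimethylmethyleneiminium iodide (Eschenmoser's salt), C=[N+](C)C.[I-]
Why: Mannich reaction of the aldehyde enol with the iminium salt and β-elimination of dimethylamine from 7 (Eschenmoser α-methylenation) install the 1,1-disubstituted alkene without touching the silyloxy stereocentre.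

Step 5
Reactants: 8 (S)-3-[(tert-butyldimethylsilyl)oxy]-6-methyl-2-methylidenehept-5-enal; 9 2-(triphenyl-λ5-phosphanylidene)acetaldehyde
Product: 10 (2E,5S)-5-[(tert-butyldimethylsilyl)oxy]-8-methyl-4-methylidenenona-2,7-dienal
Conditions: 9 (1.05 equiv), toluene, 70 °C
Reagents that add atoms: none
Why: Wittig olefination with the stabilised formyl ylide should give the (E)-enal and so completes the 2,4-dienal.

Step 6
Reactants: 11 methyl 3-oxopentanoate
Product: 13 3-oxopentanoic acid, via sodium 3-oxopentanoate 12 (not isolated)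
Conditions: NaOH (aq, 1.05 equiv), 0 °C → rt; HCl to pH 2, 0 °C; Et2O extraction, used at once
Reagents that add atoms: sodium hydroxide, [Na+].[OH-]
Why: Ester saponification and cold acidification give the free β-keto acid, which is used immediately because it decarboxylates slowly at room temperature.

Step 7
Reactants: 10 (2E,5S)-5-[(tert-butyldimethylsilyl)oxy]-8-methyl-4-methylidenenona-2,7-dienal; 13 3-oxopentanoic acid
Product: 17 (5R)-5-{(3S)-3-[(tert-butyldimethylsilyl)oxy]-6-methylhepta-1,5-dien-2-yl}-2-methylcyclohex-2-en-1-one, via Michael adduct acid 14 (not isolated), via keto aldehyde 15 (not isolated), via aldol 16 (not isolated)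
Conditions: 13 (2 equiv), (S)-2-[diphenyl(trimethylsilyloxy)methyl]pyrrolidine (20 mol%), Cu(O2CCHMe2)2 (10 mol%), toluene, 0 °C → rt; then Bn2NH·CF3CO2H (30 mol%), 40 °C
Reagents that add atoms: none
Why: The divalent copper carboxylate of 13 is a soft chelated enolate that adds through its C2 to the β-carbon (C3) of the (E)-iminium ion formed from 10 and the prolinol silyl ether (iminium-catalysed Michael addition); adduct 14 loses CO2 to give 1,5-keto aldehyde 15, whose ethyl-side enol attacks the aldehyde and dehydrates to the enone (Robinson-type aldol condensation). The closest known reaction type is the amine-catalysed Michael/aldol-condensation annulation of β-keto esters or β-keto acids with enals to 5-substituted cyclohex-2-enones. The one ring is closed in a 6-(enolendo)-exo-trig aldol step, the only cyclisation of 15 that gives an unstrained ring (the alternatives are four-membered). The one new stereocentre (C5 of 17) is set by the catalyst, whose diphenyl(silyloxy)methyl group shields the Re face of C3 of the s-trans iminium ion so that the nucleophile enters from the Si face and should give 5R whatever the influence of the remote silyloxy stereocentre. The step needs 1,4- rather than 1,6-addition to the 2,4-dienal, which rests on the higher electrophilicity of the carbon next to the iminium carbon in dienyl iminium ions whose β-position is unsubstituted. It also needs acid-free ring closure to spare the allylic silyl ether and the 1,5-diene, which the ammonium salt secures.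

Step 8
Reactants: 17 (5R)-5-{(3S)-3-[(tert-butyldimethylsilyl)oxy]-6-methylhepta-1,5-dien-2-yl}-2-methylcyclohex-2-en-1-one
Product: 18 (5R)-5-{(3S)-3-[(tert-butyldimethylsilyl)oxy]-4-[(2R)-3,3-dimethyloxiran-2-yl]but-1-en-2-yl}-2-methylcyclohex-2-en-1-one
Conditions: 1,2:4,5-di-O-isopropylidene-β-D-erythro-2,3-hexodiulo-2,6-pyranose (30 mol%), KHSO5 (1.4 equiv), K2CO3, Bu4NHSO4, MeCN/CH2(OMe)2/aq. Na2B4O7 buffer, 0 °C
Reagents that add atoms: potassium peroxymonosulfate, [K+].[O-]S(=O)(=O)OO
Why: Shi asymmetric epoxidation: the chiral dioxirane from the D-fructose-derived ketone should epoxidise the electron-rich trisubstituted alkene in preference to the hindered 1,1-disubstituted alkene and the enone, and its spiro transition state should deliver oxygen to the face that gives the (R)-oxirane.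

Step 9
Reactants: 18 (5R)-5-{(3S)-3-[(tert-butyldimethylsilyl)oxy]-4-[(2R)-3,3-dimethyloxiran-2-yl]but-1-en-2-yl}-2-methylcyclohex-2-en-1-one
Product: 19 (1R,5R)-5-{(3S)-3-[(tert-butyldimethylsilyl)oxy]-4-[(2R)-3,3-dimethyloxiran-2-yl]but-1-en-2-yl}-2-methylcyclohex-2-en-1-ol
Conditions: NaBH4, CeCl3·7H2O, MeOH, −78 °C
Reagents that add atoms: none
Why: Luche 1,2-reduction with axial hydride delivery should give the pseudo-equatorial alcohol cis to the C5 substituent, as in the reduction of carvone to cis-carveol.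

Step 10
Reactants: 19 (1R,5R)-5-{(3S)-3-[(tert-butyldimethylsilyl)oxy]-4-[(2R)-3,3-dimethyloxiran-2-yl]but-1-en-2-yl}-2-methylcyclohex-2-en-1-ol
Product: 20 (1R,2R,4S,6S)-4-{(3S)-3-[(tert-butyldimethylsilyl)oxy]-4-[(2R)-3,3-dimethyloxiran-2-yl]but-1-en-2-yl}-1-methyl-7-oxabicyclo[4.1.0]heptan-2-ol
Conditions: VO(acac)2 (5 mol%), t-BuOOH (1.5 equiv), CH2Cl2, 0 °C → rt
Reagents that add atoms: tert-butyl hydroperoxide, CC(C)(C)OO
Why: Vanadium-catalysed hydroxyl-directed epoxidation delivers oxygen to the allylic alkene from the face of the hydroxyl, which places the ring oxirane cis to the side chain and leaves the non-allylic alkene untouched.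

Step 11
Reactants: 20 (1R,2R,4S,6S)-4-{(3S)-3-[(tert-butyldimethylsilyl)oxy]-4-[(2R)-3,3-dimethyloxiran-2-yl]but-1-en-2-yl}-1-methyl-7-oxabicyclo[4.1.0]heptan-2-ol
Product: 21 (1S,4R,6S)-4-{(3S)-3-[(tert-butyldimethylsilyl)oxy]-4-[(2R)-3,3-dimethyloxiran-2-yl]but-1-en-2-yl}-1-methyl-7-oxabicyclo[4.1.0]heptan-2-one
Conditions: Dess–Martin periodinane, NaHCO3, CH2Cl2, rt
Reagents that add atoms: none
Why: Dess–Martin oxidation returns the ketone under buffered conditions and completes the oxidation-level detour that sets the oxirane face, which direct nucleophilic epoxidation of the enone would be expected to set the other way.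

Step 12
Reactants: 21 (1S,4R,6S)-4-{(3S)-3-[(tert-butyldimethylsilyl)oxy]-4-[(2R)-3,3-dimethyloxiran-2-yl]but-1-en-2-yl}-1-methyl-7-oxabicyclo[4.1.0]heptan-2-one
Product: 23 (1S,3S,4S,6S)-4-{(3S)-3-[(tert-butyldimethylsilyl)oxy]-4-[(2R)-3,3-dimethyloxiran-2-yl]but-1-en-2-yl}-3-hydroxy-1-methyl-7-oxabicyclo[4.1.0]heptan-2-one, via lithium enolate 22 (not isolated)
Conditions: LiN(i-Pr)2 (1.2 equiv), THF, −78 °C; then trans-3-phenyl-2-(phenylsulfonyl)oxaziridine (1.5 equiv), −78 °C; aq. NH4Cl
Reagents that add atoms: trans-3-phenyl-2-(phenylsulfonyl)oxaziridine, O=S(=O)(c1ccccc1)N1OC1c1ccccc1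
Why: Deprotonation can occur only at the CH2 next to the ketone (the other α-carbon is quaternary), and oxygen transfer from the N-sulfonyloxaziridine to enolate 22 (Davis enolate hydroxylation) should take place on the face opposite to both the adjacent side chain and the oxirane, giving the trans ketol, which is also the thermodynamic epimer.

Step 13
Reactants: 23 (1S,3S,4S,6S)-4-{(3S)-3-[(tert-butyldimethylsilyl)oxy]-4-[(2R)-3,3-dimethyloxiran-2-yl]but-1-en-2-yl}-3-hydroxy-1-methyl-7-oxabicyclo[4.1.0]heptan-2-one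
Product: 24 (1S,3S,4S,6S)-4-{(3S)-4-[(2R)-3,3-dimethyloxiran-2-yl]-3-hydroxybut-1-en-2-yl}-3-hydroxy-1-methyl-7-oxabicyclo[4.1.0]heptan-2-one
Conditions: Bu4NF (1.5 equiv), AcOH (1.5 equiv), THF, 0 °C → rt
Reagents that add atoms: none
Why: Fluoride-mediated desilylation buffered with acetic acid should free the side-chain hydroxyl without exposing the ketol and the two oxiranes to strong base or acid.

Step 14
Reactants: 24 (1S,3S,4S,6S)-4-{(3S)-4-[(2R)-3,3-dimethyloxiran-2-yl]-3-hydroxybut-1-en-2-yl}-3-hydroxy-1-methyl-7-oxabicyclo[4.1.0]heptan-2-one; 25 angelic acid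
Product: 28 (1S,3S,4S,6S)-4-{(3S)-4-[(2R)-3,3-dimethyloxiran-2-yl]-3-[(Z)-2-methylbut-2-enoyloxy]but-1-en-2-yl}-1-methyl-2-oxo-7-oxabicyclo[4.1.0]heptan-3-yl (Z)-2-methylbut-2-enoate, via mixed anhydride 26 (not isolated), via side-chain mono-angelate 27 (not isolated)
Conditions: 25 (4 equiv), 2,4,6-Cl3C6H2COCl (4 equiv), Et3N, toluene, rt; then 24, toluene, 70 °C
Reagents that add atoms: none
Why: Acyl transfer from the preformed mixed anhydride 26 (Yamaguchi-type esterification run without a nucleophilic catalyst) should acylate first the allylic and then the ketol hydroxyl, and it avoids the Z to E isomerisation that nucleophilic catalysts cause in angeloyl donors.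

## Compound list

1 | ethyl (R)-4-chloro-3-hydroxybutanoate | CCOC(=O)C[C@@H](O)CCl | starting material
2 | (2-methylprop-1-en-1-yl)magnesium bromide | CC(C)=C[Mg]Br | starting material
3 | ethyl (R)-2-(oxiran-2-yl)acetate | CCOC(=O)C[C@@H]1CO1 | intermediate
4 | ethyl (S)-3-hydroxy-6-methylhept-5-enoate | CCOC(=O)C[C@@H](O)CC=C(C)C | intermediate
5 | ethyl (S)-3-[(tert-butyldimethylsilyl)oxy]-6-methylhept-5-enoate | CCOC(=O)C[C@@H](O[Si](C)(C)C(C)(C)C)CC=C(C)C | intermediate
6 | (S)-3-[(tert-butyldimethylsilyl)oxy]-6-methylhept-5-enal | O=CC[C@@H](O[Si](C)(C)C(C)(C)C)CC=C(C)C | intermediate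
7 | (3S)-3-[(tert-butyldimethylsilyl)oxy]-2-[(dimethylamino)methyl]-6-methylhept-5-enal (both C2 epimers) | O=CC(CN(C)C)[C@@H](O[Si](C)(C)C(C)(C)C)CC=C(C)C | intermediate
8 | (S)-3-[(tert-butyldimethylsilyl)oxy]-6-methyl-2-methylidenehept-5-enal | O=CC(=C)[C@@H](O[Si](C)(C)C(C)(C)C)CC=C(C)C | intermediate
9 | 2-(triphenyl-λ5-phosphanylidene)acetaldehyde | O=CC=P(c1ccccc1)(c1ccccc1)c1ccccc1 | starting material
10 | (2E,5S)-5-[(tert-butyldimethylsilyl)oxy]-8-methyl-4-methylidenenona-2,7-dienal | O=C/C=C/C(=C)[C@@H](O[Si](C)(C)C(C)(C)C)CC=C(C)C | intermediate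
11 | methyl 3-oxopentanoate | CCC(=O)CC(=O)OC | starting material
12 | sodium 3-oxopentanoate | CCC(=O)CC(=O)[O-].[Na+] | intermediate
13 | 3-oxopentanoic acid | CCC(=O)CC(=O)O | intermediate
14 | (3R)-3-{(3S)-3-[(tert-butyldimethylsilyl)oxy]-6-methylhepta-1,5-dien-2-yl}-5-oxo-2-propanoylpentanoic acid (both C2 epimers) | C=C([C@@H](O[Si](C)(C)C(C)(C)C)CC=C(C)C)[C@@H](C(C(=O)O)C(=O)CC)CC=O | intermediate
15 | (3R)-3-{(3S)-3-[(tert-butyldimethylsilyl)oxy]-6-methylhepta-1,5-dien-2-yl}-5-oxoheptanal | C=C([C@@H](O[Si](C)(C)C(C)(C)C)CC=C(C)C)[C@@H](CC(=O)CC)CC=O | intermediate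
16 | (5R)-5-{(3S)-3-[(tert-butyldimethylsilyl)oxy]-6-methylhepta-1,5-dien-2-yl}-3-hydroxy-2-methylcyclohexan-1-one (mixture at C2 and C3) | C=C([C@@H](O[Si](C)(C)C(C)(C)C)CC=C(C)C)[C@@H]1CC(O)C(C)C(=O)C1 | intermediate
17 | (5R)-5-{(3S)-3-[(tert-butyldimethylsilyl)oxy]-6-methylhepta-1,5-dien-2-yl}-2-methylcyclohex-2-en-1-one | C=C([C@@H](O[Si](C)(C)C(C)(C)C)CC=C(C)C)[C@@H]1CC=C(C)C(=O)C1 | intermediate
18 | (5R)-5-{(3S)-3-[(tert-butyldimethylsilyl)oxy]-4-[(2R)-3,3-dimethyloxiran-2-yl]but-1-en-2-yl}-2-methylcyclohex-2-en-1-one | C=C([C@@H](O[Si](C)(C)C(C)(C)C)C[C@H]1OC1(C)C)[C@@H]1CC=C(C)C(=O)C1 | intermediate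
19 | (1R,5R)-5-{(3S)-3-[(tert-butyldimethylsilyl)oxy]-4-[(2R)-3,3-dimethyloxiran-2-yl]but-1-en-2-yl}-2-methylcyclohex-2-en-1-ol (hydroxyl cis to the side chain) | C=C([C@@H](O[Si](C)(C)C(C)(C)C)C[C@H]1OC1(C)C)[C@@H]1CC=C(C)[C@H](O)C1 | intermediate
20 | (1R,2R,4S,6S)-4-{(3S)-3-[(tert-butyldimethylsilyl)oxy]-4-[(2R)-3,3-dimethyloxiran-2-yl]but-1-en-2-yl}-1-methyl-7-oxabicyclo[4.1.0]heptan-2-ol (hydroxyl, ring oxirane and side chain on one face) | C=C([C@@H](O[Si](C)(C)C(C)(C)C)C[C@H]1OC1(C)C)[C@@H]1C[C@@H]2O[C@]2(C)[C@H](O)C1 | intermediate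
21 | (1S,4R,6S)-4-{(3S)-3-[(tert-butyldimethylsilyl)oxy]-4-[(2R)-3,3-dimethyloxiran-2-yl]but-1-en-2-yl}-1-methyl-7-oxabicyclo[4.1.0]heptan-2-one | C=C([C@@H](O[Si](C)(C)C(C)(C)C)C[C@H]1OC1(C)C)[C@@H]1C[C@@H]2O[C@]2(C)C(=O)C1 | intermediate
22 | lithium enolate of ketone 21 (enolate C2=C3 of the oxabicycloheptane) | C=C([C@@H](O[Si](C)(C)C(C)(C)C)C[C@H]1OC1(C)C)[C@@H]1C[C@@H]2O[C@]2(C)C([O-])=C1.[Li+] | intermediate
23 | (1S,3S,4S,6S)-4-{(3S)-3-[(tert-butyldimethylsilyl)oxy]-4-[(2R)-3,3-dimethyloxiran-2-yl]but-1-en-2-yl}-3-hydroxy-1-methyl-7-oxabicyclo[4.1.0]heptan-2-one | C=C([C@@H](O[Si](C)(C)C(C)(C)C)C[C@H]1OC1(C)C)[C@@H]1C[C@@H]2O[C@]2(C)C(=O)[C@H]1O | intermediate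
24 | (1S,3S,4S,6S)-4-{(3S)-4-[(2R)-3,3-dimethyloxiran-2-yl]-3-hydroxybut-1-en-2-yl}-3-hydroxy-1-methyl-7-oxabicyclo[4.1.0]heptan-2-one | C=C([C@@H](O)C[C@H]1OC1(C)C)[C@@H]1C[C@@H]2O[C@]2(C)C(=O)[C@H]1O | intermediate
25 | angelic acid, (Z)-2-methylbut-2-enoic acid | C/C=C(/C)C(=O)O | starting material
26 | (Z)-2-methylbut-2-enoic 2,4,6-trichlorobenzoic anhydride | C/C=C(/C)C(=O)OC(=O)c1c(Cl)cc(Cl)cc1Cl | intermediate
27 | (1S,3S,4S,6S)-4-{(3S)-4-[(2R)-3,3-dimethyloxiran-2-yl]-3-[(Z)-2-methylbut-2-enoyloxy]but-1-en-2-yl}-3-hydroxy-1-methyl-7-oxabicyclo[4.1.0]heptan-2-one | C=C([C@H](C[C@H]1OC1(C)C)OC(=O)/C(C)=C\C)[C@@H]1C[C@@H]2O[C@]2(C)C(=O)[C@H]1O | intermediate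
28 | (1S,3S,4S,6S)-4-{(3S)-4-[(2R)-3,3-dimethyloxiran-2-yl]-3-[(Z)-2-methylbut-2-enoyloxy]but-1-en-2-yl}-1-methyl-2-oxo-7-oxabicyclo[4.1.0]heptan-3-yl (Z)-2-methylbut-2-enoate | C=C([C@H](C[C@H]1OC1(C)C)OC(=O)/C(C)=C\C)[C@@H]1C[C@@H]2O[C@]2(C)C(=O)[C@H]1OC(=O)/C(C)=C\C | target

## Step count and risks

Total step count: 14. Longest linear sequence: 13 steps (steps 1–5 and 7–14; step 6 is a one-step side branch).

**Step 7.** Vinylogous (1,6-) attack at the unsubstituted methylene terminus of the dienyl iminium ion, or oligomerisation of the dienal, may outrun the desired 1,4-addition. The fallback sets out from 8 and masks the future exocyclic alkene as a thioether so that the acceptor is a plain enal. Conjugate addition of thiophenol to 8 (PhSH, cat. Et3N, CH2Cl2, 0 °C) gives (3S)-3-[(tert-butyldimethylsilyl)oxy]-6-methyl-2-[(phenylsulfanyl)methyl]hept-5-enal F1. Wittig olefination with 9 gives (2E,5S)-5-[(tert-butyldimethylsilyl)oxy]-8-methyl-4-[(phenylsulfanyl)methyl]nona-2,7-dienal F2, which has no vinylogous position. The same amine/copper annulation with 13 gives (5R)-5-{(3S)-3-[(tert-butyldimethylsilyl)oxy]-6-methyl-1-(phenylsulfanyl)hept-5-en-2-yl}-2-methylcyclohex-2-en-1-one F3. NaIO4 (MeOH/H2O, 0 °C) oxidises it to the corresponding phenyl sulfoxide F4, and thermolysis (toluene, NaHCO3, 110 °C) eliminates benzenesulfenic acid towards the only β-hydrogen, which unveils the 1,1-disubstituted alkene and comes back to the route at 17. Both epimers at the sulfur-bearing branch carbon converge in this elimination.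

**Step 14.** Isomerisation of the angeloyl group to tigloyl during acyl transfer, incomplete acylation of the hindered ketol hydroxyl, or base-induced degradation of the hydroxy epoxy ketone may spoil the final step. The fallback sets out from 24 and builds the (Z)-alkenes on the esters instead of transferring them. Both hydroxyls are esterified with 2-[bis(2,2,2-trifluoroethoxy)phosphoryl]propanoic acid (N,N'-diisopropylcarbodiimide, cat. 4-(dimethylamino)pyridine, CH2Cl2, 0 °C) to give the bis(2-phosphonopropanoate) of diol 24 F5. A twofold Still–Gennari olefination with acetaldehyde (KN(SiMe3)2, 18-crown-6, THF, −78 °C) should then form both (Z)-2-methylbut-2-enoates and comes back to the route at 28.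

**Step 12.** The lithium enolate of the epoxy ketone may fragment (oxirane opening or Favorskii-type pathways), or oxygen transfer may be incomplete or unselective. The fallback sets out from 21 and oxidises a neutral silyl enol ether instead. Adding LiN(i-Pr)2 to 21 in the presence of Me3SiCl (THF, −78 °C, in situ trapping) gives the trimethylsilyl enol ether of 21 F6. Rubottom oxidation with dimethyldioxirane (acetone, −40 °C), again from the face opposite to the side chain and the oxirane, gives the 3-(trimethylsilyloxy) ketone F7. Bu4NF/AcOH (THF, 0 °C) then removes both silyl groups and comes back to the route at 24, skipping 23.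

Further compounds
F1 | step 7 | (3S)-3-[(tert-butyldimethylsilyl)oxy]-6-methyl-2-[(phenylsulfanyl)methyl]hept-5-enal (both C2 epimers) | O=CC(CSc1ccccc1)[C@@H](O[Si](C)(C)C(C)(C)C)CC=C(C)C
F2 | step 7 | (2E,5S)-5-[(tert-butyldimethylsilyl)oxy]-8-methyl-4-[(phenylsulfanyl)methyl]nona-2,7-dienal (both C4 epimers) | O=C/C=C/C(CSc1ccccc1)[C@@H](O[Si](C)(C)C(C)(C)C)CC=C(C)C
F3 | step 7 | (5R)-5-{(3S)-3-[(tert-butyldimethylsilyl)oxy]-6-methyl-1-(phenylsulfanyl)hept-5-en-2-yl}-2-methylcyclohex-2-en-1-one | c1ccccc1SCC([C@@H](O[Si](C)(C)C(C)(C)C)CC=C(C)C)[C@@H]1CC=C(C)C(=O)C1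
F4 | step 7 | (5R)-5-{(3S)-3-[(tert-butyldimethylsilyl)oxy]-6-methyl-1-(phenylsulfinyl)hept-5-en-2-yl}-2-methylcyclohex-2-en-1-one | O=S(c1ccccc1)CC([C@@H](O[Si](C)(C)C(C)(C)C)CC=C(C)C)[C@@H]1CC=C(C)C(=O)C1
F5 | step 14 | bis{2-[bis(2,2,2-trifluoroethoxy)phosphoryl]propanoate} of diol 24 | C=C([C@H](C[C@H]1OC1(C)C)OC(=O)C(C)P(=O)(OCC(F)(F)F)OCC(F)(F)F)[C@@H]1C[C@@H]2O[C@]2(C)C(=O)[C@H]1OC(=O)C(C)P(=O)(OCC(F)(F)F)OCC(F)(F)F
F6 | step 12 | trimethylsilyl enol ether of ketone 21 | C=C([C@@H](O[Si](C)(C)C(C)(C)C)C[C@H]1OC1(C)C)[C@@H]1C[C@@H]2O[C@]2(C)C(O[Si](C)(C)C)=C1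
F7 | step 12 | (1S,3S,4S,6S)-4-{(3S)-3-[(tert-butyldimethylsilyl)oxy]-4-[(2R)-3,3-dimethyloxiran-2-yl]but-1-en-2-yl}-1-methyl-3-[(trimethylsilyl)oxy]-7-oxabicyclo[4.1.0]heptan-2-one | C=C([C@@H](O[Si](C)(C)C(C)(C)C)C[C@H]1OC1(C)C)[C@@H]1C[C@@H]2O[C@]2(C)C(=O)[C@H]1O[Si](C)(C)C
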